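**Retrosynthetic overview**
- Ring C is the only ring built. Cutting O1–C2 (retro-oxa-Michael) gives the fully unprotected 3'-geranyl-2',4',6',3-tetrahydroxy-4,5-dimethoxychalcone.
- That closure is the last step. One catalytic, chalcone-isomerase-like event sets C2 as (S) and selects 6'-OH over 2'-OH, which gives 6-geranyl rather than 8-geranyl.
- Cutting Cα=Cβ of the chalcone (polyanion Claisen–Schmidt, no protecting groups) gives 3-geranylphloroacetophenone and 3-hydroxy-4,5-dimethoxybenzaldehyde.
- Cutting the aryl–geranyl bond gives phloroacetophenone and geranyl bromide. C3 and C5 are equivalent, so there is no regiochemical issue.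
- Rings A and B are bought.

Assumption: the three starting materials and the thiourea catalyst are catalogue items, and the sense of induction (quinidine series gives 2S) is assigned by analogy with intermolecular conjugate additions to chalcones in this catalyst family and is checked by CD and chiral HPLC on the first run.

**Route**

Step 1
Reactants: 1 2,4,6-trihydroxyacetophenone; 2 (E)-geranyl bromide
Product: 3 3-geranyl-2,4,6-trihydroxyacetophenone
Conditions: 1 (1.5 equiv), 2 (1.0 equiv), K2CO3 (1.2 equiv), acetone, reflux, 8 h
Reagents that add atoms: none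
Why: Base-mediated C-alkylation (SN2) of the ambident phloroacetophenone anion, whose ring carbons react like the central carbon of a vinylogous 1,3-dicarbonyl; C3 and C5 are equivalent so only one mono-C-geranyl product exists, the excess of 1 limits double alkylation, direct displacement at the primary allylic carbon keeps the E-alkene, and no stereocentre is formed.

Step 2
Reactants: 3 3-geranyl-2,4,6-trihydroxyacetophenone; 4 3-hydroxy-4,5-dimethoxybenzaldehyde
Product: 6 (E)-3'-geranyl-2',4',6',3-tetrahydroxy-4,5-dimethoxychalcone, via lithium aldolate 5 (not isolated)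
Conditions: LiN(SiMe3)2 (5.5 equiv in all), THF, −78 °C → rt, 16 h; then cold 1 M HCl to pH 3–4, 0 °C; quick chromatography on acid-washed silica
Reagents that add atoms: none
Why: Protecting-group-free Claisen–Schmidt condensation (aldol addition, then E1cB loss of LiOH): excess amide base turns every phenol into its lithium phenoxide and still enolises the methyl ketone, the phenoxide of 4 is meta to the formyl group and does not deactivate it, the conjugated E-enone is the thermodynamic product, the polyanionic chalcone stays open, and cold acidification passes quickly through the pH range in which the neutral chalcone would close racemically.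

Step 3
Reactants: 6 (E)-3'-geranyl-2',4',6',3-tetrahydroxy-4,5-dimethoxychalcone
Product: 8 (2S)-6-geranyl-5,7,3'-trihydroxy-4',5'-dimethoxyflavanone, via chromen-4-ol enol 7 (not isolated)
Conditions: N-[3,5-bis(trifluoromethyl)phenyl]-N'-[(9R)-6'-methoxycinchonan-9-yl]thiourea (15 mol %), 4 Å molecular sieves, toluene/MTBE 3:1 (0.02 M), −25 °C, 72 h; cold silica plug (eluent with 0.5% AcOH)
Reagents that add atoms: none
Why: Proposed new method: a chalcone-isomerase-like catalytic enantioselective 6-endo-trig intramolecular oxa-Michael addition in which the quinuclidine nitrogen deprotonates the less hindered and more acidic 6'-OH (the 2'-OH, buttressed by the geranyl group, stays locked in its hydrogen bond to C=O and becomes the 5-OH next to geranyl, hence the 6-geranyl isomer) while the thiourea N–H bonds hold the carbonyl/enolate oxygen so that the phenoxide closes on the Si face of C-β and sets (2S) before enol 7 tautomerises; no activating ester should be needed because 2',4',6'-trihydroxychalcones already cyclise under weak general-base catalysis, the 5-OH-chelated flavanone is far more stable than the chalcone so closure is practically irreversible at −25 °C, and the uncatalysed background is negligible in an aprotic medium, the closest known reaction types being the cinchona-thiourea oxa-Michael cyclisation of ester-activated 2'-hydroxychalcones to flavanones and the cinchona-base cyclisation of 2',6'-dihydroxychalcones.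

**Compound list**
1 | 2,4,6-trihydroxyacetophenone (phloroacetophenone) | CC(=O)c1c(O)cc(O)cc1O | starting material
2 | (E)-geranyl bromide, (2E)-1-bromo-3,7-dimethylocta-2,6-diene | BrC/C=C(\C)CCC=C(C)C | starting material
3 | 1-{3-[(2E)-3,7-dimethylocta-2,6-dien-1-yl]-2,4,6-trihydroxyphenyl}ethanone | CC(=O)c1c(O)cc(O)c(C/C=C(\C)CCC=C(C)C)c1O | intermediate
4 | 3-hydroxy-4,5-dimethoxybenzaldehyde | COc1cc(C=O)cc(O)c1OC | starting material
5 | aldol adduct, 1-(3-geranyl-2,4,6-trihydroxyphenyl)-3-hydroxy-3-(3-hydroxy-4,5-dimethoxyphenyl)propan-1-one, racemic at the carbinol carbon, present as its lithium salt | COc1cc(C(O)CC(=O)c2c(O)cc(O)c(C/C=C(\C)CCC=C(C)C)c2O)cc(O)c1OC | intermediate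
6 | (E)-3'-geranyl-2',4',6',3-tetrahydroxy-4,5-dimethoxychalcone | COc1cc(/C=C/C(=O)c2c(O)cc(O)c(C/C=C(\C)CCC=C(C)C)c2O)cc(O)c1OC | intermediate
7 | (2S)-6-geranyl-2-(3-hydroxy-4,5-dimethoxyphenyl)-2H-chromene-4,5,7-triol (enol of 8) | COc1cc([C@@H]2C=C(O)c3c(cc(O)c(C/C=C(\C)CCC=C(C)C)c3O)O2)cc(O)c1OC | intermediate
8 | (2S)-6-geranyl-5,7,3'-trihydroxy-4',5'-dimethoxyflavanone (CNP0228243.1) | COc1cc([C@@H]2CC(=O)c3c(cc(O)c(C/C=C(\C)CCC=C(C)C)c3O)O2)cc(O)c1OC | target

**Totals**
- Total step count: 3.
- Longest linear sequence: 3.

**Steps most likely to fail**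

Step 3 is the riskiest.
- The ee may be only moderate.
- Some material may leak to the 8-geranyl isomer through 2'-OH.
- The sense of induction is not proven for this substrate.
- The fallback sets out from 6 and comes back at 8. Chalcone 6 is closed without induction (NaOAc, EtOH, 40 °C) to racemic 6-geranyl-5,7,3'-trihydroxy-4',5'-dimethoxyflavanone F1, and the minor 8-geranyl isomer is removed by chromatography.
- F1 is then kinetically resolved by asymmetric transfer hydrogenation with RuCl[(R,R)-TsDPEN](p-cymene) in HCO2H/Et3N and EtOAc at rt, stopped near 55% conversion.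
- The (2R)-ketone is the matched substrate and is reduced to cis-(2R,4R)-6-geranyl-2-(3-hydroxy-4,5-dimethoxyphenyl)chromane-4,5,7-triol F2. The isolated geranyl alkenes are untouched.
- The unreacted (2S)-ketone 8 is separated on silica. The yield ceiling is 50%.

Step 2 comes next.
- The pentalithiated system may be poorly soluble or sluggish.
- Chalcone 6 may partly close to racemic flavanone at work-up. Any such flavanone must be removed, or it lowers the final ee.
- The fallback sets out from 3 and 4 and comes back at 6. MOMCl and iPr2NEt in CH2Cl2 convert 3 into 1-[3-geranyl-2-hydroxy-4,6-bis(methoxymethoxy)phenyl]ethanone F3.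
- The same reagents convert 4 into 3,4-dimethoxy-5-(methoxymethoxy)benzaldehyde F4.
- A classical KOH/EtOH–H2O condensation at rt then gives the tris-MOM chalcone F5.
- Brief HCl in MeOH at rt removes all three acetals and gives 6. Which ortho-OH stays free in F3 does not matter, because everything is unmasked before the key step.

Step 1 is the least risky of the three. The expected yield is only about 40–50%, with O-geranyl and digeranyl by-products.
- The fallback sets out from 1 and comes back at 3. Geraniol with ClCO2Me and pyridine gives geranyl methyl carbonate F6.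
- F6 then alkylates 1 under zerovalent palladium catalysis (Pd(PPh3)4, 5 mol %, THF, 40 °C) by a Tsuji–Trost reaction with no added base.
- O-allylation is reversible under these conditions, so material funnels to the C-alkylated product.
- The soft carbon nucleophile attacks the unsubstituted allyl terminus and gives linear (E)-3.

Further compounds
F1 | step 3 | racemic 6-geranyl-5,7,3'-trihydroxy-4',5'-dimethoxyflavanone | COc1cc(C2CC(=O)c3c(cc(O)c(C/C=C(\C)CCC=C(C)C)c3O)O2)cc(O)c1OC
F2 | step 3 | cis-(2R,4R)-6-geranyl-2-(3-hydroxy-4,5-dimethoxyphenyl)chromane-4,5,7-triol | COc1cc([C@H]2C[C@@H](O)c3c(cc(O)c(C/C=C(\C)CCC=C(C)C)c3O)O2)cc(O)c1OC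
F3 | step 2 | 1-[3-geranyl-2-hydroxy-4,6-bis(methoxymethoxy)phenyl]ethanone | CC(=O)c1c(OCOC)cc(OCOC)c(C/C=C(\C)CCC=C(C)C)c1O
F4 | step 2 | 3,4-dimethoxy-5-(methoxymethoxy)benzaldehyde | COCOc1cc(C=O)cc(OC)c1OC
F5 | step 2 | (E)-3'-geranyl-2'-hydroxy-4,5-dimethoxy-3,4',6'-tris(methoxymethoxy)chalcone | COCOc1cc(/C=C/C(=O)c2c(OCOC)cc(OCOC)c(C/C=C(\C)CCC=C(C)C)c2O)cc(OC)c1OC
F6 | step 1 | geranyl methyl carbonate | COC(=O)OC/C=C(\C)CCC=C(C)C
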